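**Retrosynthetic overview**

Ring letters: A = arene; B = five-membered ring fused to A; C = cyclohexene; D = six-membered ring holding both ketone carbons; E = cyclopentanone ring bearing the isopropenyl group. D and E together form a bicyclo[3.2.1]octane.
The hydroquinone comes from its bis(methyl ether) by oxidative demethylation and reduction.
Rings B and C are opened together at the aryl–CH bond and at the CH2–C(quaternary) bond. This gives an aryl iodide, a 3-methylbuta-1,3-dienyl group on the D/E bridgehead and an alpha-aryl ketone, which a domino Heck carbopalladation/allylic alkylation rejoins. Enabling feature: in ring C the C=C lies between the benzylic CH bonded to ring A and the CH2 bonded to the quaternary carbon that is alpha to the ring D ketone and sits on the neighbouring carbon of ring A. The unit Ar–CH–CH=C(Me)–CH2–C(alpha) is therefore the pattern of a 1,4-addition of aryl and enolate across a diene.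
The dienyl group comes from a bridgehead ester and the ring D ketone from a nitro group. Ring D is built on ring E by alpha,alpha'-annulation of an (S)-configured cyclopentanone beta-keto ester with a 3-aryl-2-nitroallyl acetate.
Order of ring formation: A and E are bought, then D, then B, then C last.

Key step: step 12

Assumption: in 10–17 the aryl-bearing carbon is epimerisable, and the nitro- and hydroxyl-bearing carbons of 11 and 14 are erased later, so these centres are drawn without configuration.

**Step 1**
Reactants: 1 2,5-dimethoxybenzaldehyde
Product: 3 2-iodo-3,6-dimethoxybenzaldehyde, via lithiated amino alkoxide 2 (not isolated)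
Conditions: MeNHCH2CH2NMe2, n-BuLi, THF, -20 °C; add 1; n-BuLi (excess), -20 °C; I2, -78 °C to rt; H2O
Reagents that add atoms: iodine, II
Why: In situ protection of the aldehyde as an alpha-amino alkoxide followed by directed ortho-lithiation, in which the alkoxide side arm and the 5-methoxy group together direct the metal to the CH between them, and iodine then traps the aryllithium.

**Step 2**
Reactants: 3 2-iodo-3,6-dimethoxybenzaldehyde
Product: 4 (E)-2-iodo-1,4-dimethoxy-3-(2-nitrovinyl)benzene
Conditions: MeNO2, NH4OAc, AcOH, 95 °C
Reagents that add atoms: nitromethane, C[N+](=O)[O-]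
Why: Henry condensation with dehydration, which gives the E nitrostyrene under thermodynamic control and tolerates the aryl iodide and the ethers.

**Step 3**
Reactants: 4 (E)-2-iodo-1,4-dimethoxy-3-(2-nitrovinyl)benzene
Product: 5 (E)-3-(2-iodo-3,6-dimethoxyphenyl)-2-nitroprop-2-en-1-ol
Conditions: aq HCHO, imidazole, anthranilic acid (cat.), THF, rt
Reagents that add atoms: formaldehyde, C=O
Why: Morita–Baylis–Hillman-type hydroxymethylation of a nitroalkene, in which imidazole adds reversibly to the beta-carbon, the nitronate adds to formaldehyde, and loss of imidazole restores the E alkene with aryl trans to nitro.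

**Step 4**
Reactants: 5 (E)-3-(2-iodo-3,6-dimethoxyphenyl)-2-nitroprop-2-en-1-ol
Product: 6 (E)-3-(2-iodo-3,6-dimethoxyphenyl)-2-nitroallyl acetate
Conditions: Ac2O, pyridine, CH2Cl2, 0 °C
Reagents that add atoms: acetic anhydride, CC(=O)OC(C)=O
Why: Plain O-acetylation under weakly basic conditions turns the allylic hydroxyl into the leaving group needed for the addition–elimination of step 7.

**Step 5**
Reactants: 7 cyclopent-2-en-1-one
Product: 8 (S)-3-(prop-1-en-2-yl)cyclopentan-1-one
Conditions: potassium isopropenyltrifluoroborate, [Rh(cod)2]BF4 (cat.), (S)-BINAP (cat.), toluene/H2O, 100 °C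
Reagents that add atoms: potassium isopropenyltrifluoroborate, [K+].C=C(C)[B-](F)(F)F
Why: Rhodium-catalysed asymmetric conjugate addition (Hayashi–Miyaura reaction) of an alkenylboron reagent, in which the (S)-BINAP complex should deliver the alkenyl group to the enone face that gives the S ketone, as it does for other aryl and alkenyl groups on cyclopentenone; this sets the isopropenyl-bearing stereocentre.

**Step 6**
Reactants: 8 (S)-3-(prop-1-en-2-yl)cyclopentan-1-one
Product: 9 methyl (4S)-2-oxo-4-(prop-1-en-2-yl)cyclopentane-1-carboxylate (keto–enol and C1-epimer mixture)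
Conditions: NaH, (MeO)2CO, THF, reflux; AcOH quench
Reagents that add atoms: dimethyl carbonate, COC(=O)OC
Why: Claisen-type C-acylation under equilibrating conditions, in which the product is stored as its enolate and acylation should prefer the alpha-CH2 remote from the isopropenyl-bearing carbon because the other enolate suffers allylic strain.

**Step 7**
Reactants: 9 methyl (4S)-2-oxo-4-(prop-1-en-2-yl)cyclopentane-1-carboxylate, 6 (E)-3-(2-iodo-3,6-dimethoxyphenyl)-2-nitroallyl acetate
Product: 11 methyl (1S,5R,6S)-2-(2-iodo-3,6-dimethoxyphenyl)-3-nitro-8-oxo-6-(prop-1-en-2-yl)bicyclo[3.2.1]octane-1-carboxylate, via nitroalkene 10 (not isolated)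
Conditions: DBU (2.5 equiv), THF (no alcohol), -20 °C to 40 °C
Reagents that add atoms: none
Why: Alpha,alpha'-annulation of a cyclic beta-keto ester with a 2-nitroallyl ester, in which the beta-keto ester carbon adds to the aryl-bearing alkene carbon and acetate leaves (Michael addition–elimination, SN2') to give 10, whose ketone enolises on its other side and closes ring D by intramolecular Michael addition; because the bond to the beta-keto ester carbon stays reversible (retro-Michael from the nitronate) and the open form can epimerise at the ketone alpha-CH, the mixture should drain to the more stable bicycle with the three-carbon bridge anti to the isopropenyl group, which fixes the quaternary bridgehead and the bridgehead CH relative to the existing centre.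

**Step 8**
Reactants: 11 the nitro keto ester of step 7
Product: 13 methyl (1S,5R,6S)-2-(2-iodo-3,6-dimethoxyphenyl)-3,8-dioxo-6-(prop-1-en-2-yl)bicyclo[3.2.1]octane-1-carboxylate, via potassium nitronate 12 (not isolated)
Conditions: KN(SiMe3)2, THF, -78 °C; then aq TiCl3, NH4OAc buffer, 0 °C to rt
Reagents that add atoms: water, O
Why: Nef reaction in its reductive form, in which trivalent titanium reduces the nitronate to the imine and this hydrolyses to the ketone at buffered pH, sparing the aryl iodide, the isopropenyl group and the bridged beta-keto ester, which an alkoxide would open by retro-Dieckmann cleavage.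

**Step 9**
Reactants: 13 the diketo ester of step 8
Product: 14 (1R,5R,6S)-1-(hydroxymethyl)-2-(2-iodo-3,6-dimethoxyphenyl)-6-(prop-1-en-2-yl)bicyclo[3.2.1]octane-3,8-diol
Conditions: i-Bu2AlH (excess), CH2Cl2, -78 °C to 0 °C; aq potassium sodium tartrate
Reagents that add atoms: none
Why: Exhaustive hydride reduction takes the hindered bridgehead ester to the primary alcohol and both ketones to carbinols whose configuration step 10 erases, while i-Bu2AlH leaves the aryl iodide and the alkene untouched.

**Step 10**
Reactants: 14 the triol of step 9
Product: 15 (1R,5R,6S)-2-(2-iodo-3,6-dimethoxyphenyl)-3,8-dioxo-6-(prop-1-en-2-yl)bicyclo[3.2.1]octane-1-carbaldehyde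
Conditions: Dess–Martin periodinane (excess), CH2Cl2, rt
Reagents that add atoms: none
Why: Dess–Martin oxidation of all three alcohols under neutral, non-nucleophilic conditions restores both ketones and gives the non-enolisable bridgehead aldehyde without ring-opening.

**Step 11**
Reactants: 15 the diketo aldehyde of step 10
Product: 16 (1S,5R,6S)-2-(2-iodo-3,6-dimethoxyphenyl)-1-[(1E)-3-methylbuta-1,3-dien-1-yl]-6-(prop-1-en-2-yl)bicyclo[3.2.1]octane-3,8-dione
Conditions: (EtO)2P(O)CH2C(Me)=CH2 (2.3 equiv), LiN(SiMe3)2 (2.2 equiv), THF, -78 °C to rt
Reagents that add atoms: diethyl (2-methylallyl)phosphonate, C=C(C)CP(=O)(OCC)OCC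
Why: Horner–Wadsworth–Emmons-type olefination with an allylic phosphonate anion, which should attack the aldehyde in preference to the hindered bridging ketone and to the ring D ketone (masked as its enolate by the first equivalent of anion) and give mainly the E diene, while Bredt's rule forbids a bridgehead enolate and so blocks retro-aldol loss of the side chain.

**Step 12**
Reactants: 16 the iodoaryl dienyl diketone of step 11
Product: 18 bis(methyl ether) of the target (all five rings and all five stereocentres as in 20), via allylpalladium iodide 17 (not isolated)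
Conditions: Pd2(dba)3·CHCl3 (5 mol %), P(2-furyl)3 (20 mol %), Cs2CO3 (2 equiv), DMA, 65 °C, degassed
Reagents that add atoms: none
Why: Zerovalent palladium inserts into the aryl–iodine bond, syn 5-exo-trig carbopalladation of the proximal diene C=C closes ring B and gives the eta-3-allyl complex 17, and carbonate then removes the benzylic alpha-keto hydrogen so that the enolate attacks the CH2 terminus of the allyl unit from outside the metal, closing ring C (six-membered, all three allyl carbons in the ring) and releasing the catalyst. The closest known type is Heck insertion into a 1,3-diene followed by capture of the allylpalladium intermediate by a stabilised nucleophile (1,4-aryl-alkylation of dienes), combined with Tsuji–Trost alkylation by alpha-aryl ketone enolates. The benzylic methine is set in the insertion: ring B should form cis-fused to ring D with the aryl group pseudo-axial, and in that folded transition state the diene chain and the metal should take the convex face that carries the ring E methylene and the alpha-hydrogen, not the face covered by the two ring D carbonyl carbons. The tether then sets the second quaternary carbon, because the allyl terminus reaches the planar enolate only from that same face; this is also the face anti to palladium after syn insertion into the E alkene, sigma–pi exchange at the unsubstituted CH2 terminus and at the secondary carbon repairs any mismatch of face or syn/anti geometry, and the methyl group on the central allyl carbon favours the anti geometry that a cis ring alkene needs. Regiochemistry is secured because C-attack at the inner allyl carbon would give a cyclobutane, and O-attack there gives a 2-isopropenyl dihydropyran that re-ionises or undergoes a Claisen shift to the same product. The selectivity that matters is insertion ahead of enolate O-arylation to a benzofuran, and the iodide, a simple triarylphosphine and the moderate temperature should secure it because C–O reductive elimination needs wide-bite-angle ligands and more heat.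

**Step 13**
Reactants: 18 bis(methyl ether) of the target
Product: 20 CNP0287617.1 (target hydroquinone), via quinone 19 (not isolated)
Conditions: (NH4)2Ce(NO3)6, MeCN/H2O, 0 °C; then aq Na2S2O4, EtOAc, rt
Reagents that add atoms: water, O
Why: Oxidative demethylation of the 1,4-dimethoxyarene by tetravalent cerium gives quinone 19, which cannot tautomerise because its two benzylic positions are a quaternary carbon and a bridgehead CH, and dithionite reduces it in the same flask to the hydroquinone without touching ketones, alkenes or stereocentres.

**Compound list**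

1 | 2,5-dimethoxybenzaldehyde | COc1ccc(OC)c(C=O)c1 | starting material
2 | lithiated lithium alpha-amino alkoxide of 1 | [Li]c1c(OC)ccc(OC)c1C(O[Li])N(C)CCN(C)C | intermediate
3 | 2-iodo-3,6-dimethoxybenzaldehyde | COc1ccc(OC)c(C=O)c1I | intermediate
4 | (E)-2-iodo-1,4-dimethoxy-3-(2-nitrovinyl)benzene | COc1ccc(OC)c(/C=C/[N+](=O)[O-])c1I | intermediate
5 | (E)-3-(2-iodo-3,6-dimethoxyphenyl)-2-nitroprop-2-en-1-ol | COc1ccc(OC)c(/C=C(\CO)[N+](=O)[O-])c1I | intermediate
6 | (E)-3-(2-iodo-3,6-dimethoxyphenyl)-2-nitroallyl acetate | COc1ccc(OC)c(/C=C(\COC(C)=O)[N+](=O)[O-])c1I | intermediate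
7 | cyclopent-2-en-1-one | O=C1C=CCC1 | starting material
8 | (S)-3-(prop-1-en-2-yl)cyclopentan-1-one | C=C(C)[C@H]1CCC(=O)C1 | intermediate
9 | methyl (4S)-2-oxo-4-(prop-1-en-2-yl)cyclopentane-1-carboxylate | C=C(C)[C@H]1CC(C(=O)OC)C(=O)C1 | intermediate
10 | methyl (1S,4S)-1-[1-(2-iodo-3,6-dimethoxyphenyl)-2-nitroprop-2-en-1-yl]-2-oxo-4-(prop-1-en-2-yl)cyclopentane-1-carboxylate | C=C(C)[C@H]1C[C@](C(=O)OC)(C(C(=C)[N+](=O)[O-])c2c(I)c(OC)ccc2OC)C(=O)C1 | intermediate
11 | methyl (1S,5R,6S)-2-(2-iodo-3,6-dimethoxyphenyl)-3-nitro-8-oxo-6-(prop-1-en-2-yl)bicyclo[3.2.1]octane-1-carboxylate | C=C(C)[C@H]1C[C@@]2(C(=O)OC)C(=O)[C@@H]1CC([N+](=O)[O-])C2c1c(I)c(OC)ccc1OC | intermediate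
12 | potassium nitronate of 11 | C=C(C)[C@H]1C[C@@]2(C(=O)OC)C(=O)[C@@H]1CC(=[N+]([O-])[O-])C2c1c(I)c(OC)ccc1OC.[K+] | intermediate
13 | methyl (1S,5R,6S)-2-(2-iodo-3,6-dimethoxyphenyl)-3,8-dioxo-6-(prop-1-en-2-yl)bicyclo[3.2.1]octane-1-carboxylate | C=C(C)[C@H]1C[C@@]2(C(=O)OC)C(=O)[C@@H]1CC(=O)C2c1c(I)c(OC)ccc1OC | intermediate
14 | (1R,5R,6S)-1-(hydroxymethyl)-2-(2-iodo-3,6-dimethoxyphenyl)-6-(prop-1-en-2-yl)bicyclo[3.2.1]octane-3,8-diol | C=C(C)[C@H]1C[C@@]2(CO)C(O)[C@@H]1CC(O)C2c1c(I)c(OC)ccc1OC | intermediate
15 | (1R,5R,6S)-2-(2-iodo-3,6-dimethoxyphenyl)-3,8-dioxo-6-(prop-1-en-2-yl)bicyclo[3.2.1]octane-1-carbaldehyde | C=C(C)[C@H]1C[C@@]2(C=O)C(=O)[C@@H]1CC(=O)C2c1c(I)c(OC)ccc1OC | intermediate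
16 | (1S,5R,6S)-2-(2-iodo-3,6-dimethoxyphenyl)-1-[(1E)-3-methylbuta-1,3-dien-1-yl]-6-(prop-1-en-2-yl)bicyclo[3.2.1]octane-3,8-dione | C=C(C)[C@H]1C[C@@]2(/C=C/C(C)=C)C(=O)[C@@H]1CC(=O)C2c1c(I)c(OC)ccc1OC | intermediate
17 | ring B-closed allylpalladium iodide, drawn as its sigma form at the CH2 terminus, phosphines omitted | C=C(C)[C@H]1C[C@@]23C(=O)[C@@H]1CC(=O)C2c1c(OC)ccc(OC)c1[C@H]3/C=C(/C)C[Pd]I | intermediate
18 | bis(methyl ether) of the target | C=C(C)[C@H]1C[C@@]23C(=O)[C@@H]1CC(=O)[C@@]21CC(C)=C[C@@H]3c2c(OC)ccc(OC)c21 | intermediate
19 | quinone corresponding to the target | C=C(C)[C@H]1C[C@@]23C(=O)[C@@H]1CC(=O)[C@@]21CC(C)=C[C@@H]3C2=C1C(=O)C=CC2=O | intermediate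
20 | CNP0287617.1 (isopropenyl-bearing carbon S, D/E bridgehead CH R, quaternary carbon shared by rings B to E S, aryl-bearing quaternary carbon R, benzylic methine R) | C=C(C)[C@H]1C[C@@]23C(=O)[C@@H]1CC(=O)[C@@]21CC(C)=C[C@@H]3c2c(O)ccc(O)c21 | target

**Step count and risks**

Total step count: 13. Longest linear sequence: 11 (steps 1–4 and 7–13).

Most likely to fail:

Step 12. Beta-hydride loss or enolate O-arylation may overtake capture of the allylpalladium intermediate, or the insertion may show poor facial selectivity at the benzylic methine. The fallback splits the domino into two separately tunable reactions and sets out from 16. The carbopalladation is run without carbonate and with n-Bu4NOAc as the only nucleophile (Pd(OAc)2, PPh3, DMF). This 1,4-arylacetoxylation of the diene should give the tetracyclic allylic acetate F1 in either alkene geometry, since both ionise to the same allyl complex. Epimers at the benzylic methine can be separated at this stage. The sodium enolate of F1 (NaH, THF) is then closed with Pd(PPh3)4 in a plain intramolecular Tsuji–Trost alkylation, which comes back to the route at 18.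

Step 7. The di-ortho-substituted aryl group may stall the first C–C bond formation, the equilibration may not deliver good facial selectivity at the quaternary carbon, or O-cyclisation of the enol may compete. The fallback sets out from 9 and nitrostyrene 4.
- A quinine-derived bifunctional squaramide should catalyse their Michael addition and choose the face of the beta-keto ester carbon by catalyst control, giving the nitroethyl Michael adduct F2.
- A Henry reaction with aqueous formaldehyde (Et3N cat.) gives the nitro alcohol F3.
- Ac2O/pyridine gives the nitro acetate F4.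
- DBU eliminates acetic acid, which comes back to the route at 10 and hence 11.

Step 11. The carbanion may enolise the substrate without adding to it, may open the beta-keto aldehyde at the bridging ketone, or may be stopped by the neopentyl-type crowding of the aldehyde. The fallback sets out from 15 and avoids carbanions. 2-Methylallylboronic acid pinacol ester (toluene, rt) adds to the aldehyde alone and gives the homoallylic alcohol F5. MsCl/Et3N gives the mesylate F6, and DBU removes an allylic hydrogen in an E2 elimination to the conjugated E diene, which comes back to the route at 16.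

**Further compounds**

F1 | step 12 | tetracyclic allylic acetate (rings A, B, D, E closed, H on the alpha-aryl carbon, 4-acetoxy-3-methylbut-2-enyl chain on the benzylic methine) | C=C(C)[C@H]1C[C@@]23C(=O)[C@@H]1CC(=O)C2c1c(OC)ccc(OC)c1[C@H]3C=C(C)COC(C)=O
F2 | step 7 | methyl (1S,4S)-1-[1-(2-iodo-3,6-dimethoxyphenyl)-2-nitroethyl]-2-oxo-4-(prop-1-en-2-yl)cyclopentane-1-carboxylate | C=C(C)[C@H]1C[C@](C(=O)OC)(C(C[N+](=O)[O-])c2c(I)c(OC)ccc2OC)C(=O)C1
F3 | step 7 | methyl (1S,4S)-1-[3-hydroxy-1-(2-iodo-3,6-dimethoxyphenyl)-2-nitropropyl]-2-oxo-4-(prop-1-en-2-yl)cyclopentane-1-carboxylate | C=C(C)[C@H]1C[C@](C(=O)OC)(C(C(CO)[N+](=O)[O-])c2c(I)c(OC)ccc2OC)C(=O)C1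
F4 | step 7 | acetate of F3 | C=C(C)[C@H]1C[C@](C(=O)OC)(C(C(COC(C)=O)[N+](=O)[O-])c2c(I)c(OC)ccc2OC)C(=O)C1
F5 | step 11 | 1-(1-hydroxy-3-methylbut-3-en-1-yl) analogue of 16 | C=C(C)[C@H]1C[C@@]2(C(O)CC(C)=C)C(=O)[C@@H]1CC(=O)C2c1c(I)c(OC)ccc1OC
F6 | step 11 | methanesulfonate of F5 | C=C(C)[C@H]1C[C@@]2(C(CC(C)=C)OS(C)(=O)=O)C(=O)[C@@H]1CC(=O)C2c1c(I)c(OC)ccc1OC
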